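The dihydrofuran ring B is closed last at its aryl ether bond O1–C7a (benzofuran numbering). Ring A is a guaiacyl unit whose phenol carbon C7a becomes a triflate. The precursor is an open-chain α-aryl β-hydroxy ester in which only the carbinol centre C2 has been set, by asymmetric transfer hydrogenation; its C2 oxygen displaces the triflate under palladium catalysis. The key step exploits two features: C7a lies ortho to the C3a–C3 bond, so the C2 oxygen reaches it in a five-membered closure, and C3–H is benzylic to ring A and α to the ester, so both C3 epimers funnel, in the same operation, into the favoured 2,3-trans ester. Reduction and debenzylation finish.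

Key step: step 6

Remark: ring A is the benzo ring, ring B the dihydrofuran ring, ring C the syringyl ring; the target is the (2S,3R)-trans isomer.
Assumption: methyl dihydroferulate, the (2-tert-butoxy-2-oxoethyl)zinc bromide solution and 4-(benzyloxy)-3,5-dimethoxybenzoic acid are taken as commercially available.

Step 1
Reactants: 1 methyl 3-(4-hydroxy-3-methoxyphenyl)propanoate (methyl dihydroferulate)
Product: 2 methyl 3-(4-hydroxy-3-iodo-5-methoxyphenyl)propanoate
Conditions: I2, NaHCO3, THF/H2O, 0 °C to rt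
Reagents that add atoms: iodine, II
Why: Electrophilic aromatic iodination under phenoxide control; the para position of the phenol is blocked by the side chain and one ortho position by OMe, so iodine should enter the only free ortho carbon (the future C3a).

Step 2
Reactants: 2 methyl 3-(4-hydroxy-3-iodo-5-methoxyphenyl)propanoate
Product: 3 methyl 3-[3-iodo-5-methoxy-4-(trifluoromethylsulfonyloxy)phenyl]propanoate
Conditions: Tf2O, pyridine, CH2Cl2, 0 °C
Reagents that add atoms: trifluoromethanesulfonic anhydride, O=S(=O)(OS(=O)(=O)C(F)(F)F)C(F)(F)F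
Why: O-Sulfonylation of the phenol turns the future C7a–O position into a C7a–OTf electrophile for step 6.

Step 3
Reactants: 3 methyl 3-[3-iodo-5-methoxy-4-(trifluoromethylsulfonyloxy)phenyl]propanoate, 4 (2-tert-butoxy-2-oxoethyl)zinc bromide
Product: 5 methyl 3-[3-(2-tert-butoxy-2-oxoethyl)-5-methoxy-4-(trifluoromethylsulfonyloxy)phenyl]propanoate
Conditions: Pd(dba)2 (cat.), P(t-Bu)3 (cat.), THF, rt
Reagents that add atoms: none
Why: Negishi-type coupling of a Reformatsky reagent (palladium-catalysed ester α-arylation); zerovalent palladium should insert into the C–I bond much faster than into the hindered neighbouring C–OTf bond, which is kept.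

Step 4
Reactants: 5 methyl 3-[3-(2-tert-butoxy-2-oxoethyl)-5-methoxy-4-(trifluoromethylsulfonyloxy)phenyl]propanoate, 6 4-(benzyloxy)-3,5-dimethoxybenzoic acid
Product: 8 tert-butyl 3-[4-(benzyloxy)-3,5-dimethoxyphenyl]-2-[3-methoxy-5-(3-methoxy-3-oxopropyl)-2-(trifluoromethylsulfonyloxy)phenyl]-3-oxopropanoate (racemic), via acyl imidazolide 7 (not isolated)
Conditions: 6, 1,1'-carbonyldiimidazole, THF, rt; 5, LiN(SiMe3)2 (2.1 equiv), THF, −78 °C; then the solution of 7, −78 to 0 °C; aq. NH4Cl
Reagents that add atoms: none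
Why: Crossed Claisen C-acylation of the lithium enolate of the arylacetate (the benzylic CH2 α to the ester is deprotonated in preference to the propanoate CH2) by the acyl imidazolide; the second equivalent of base stores the product as its enolate, and the new centre is racemic and configurationally labile.

Step 5
Reactants: 8 tert-butyl 3-[4-(benzyloxy)-3,5-dimethoxyphenyl]-2-[3-methoxy-5-(3-methoxy-3-oxopropyl)-2-(trifluoromethylsulfonyloxy)phenyl]-3-oxopropanoate
Product: 9 tert-butyl (3S)-3-[4-(benzyloxy)-3,5-dimethoxyphenyl]-3-hydroxy-2-[3-methoxy-5-(3-methoxy-3-oxopropyl)-2-(trifluoromethylsulfonyloxy)phenyl]propanoate (mixture of C2 epimers)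
Conditions: RuCl[(S,S)-TsDPEN](p-cymene) (cat.), HCO2H/Et3N (5:2), DMF, 40 °C
Reagents that add atoms: none
Why: Noyori–Ikariya asymmetric transfer hydrogenation with dynamic kinetic resolution; the (S,S)-catalyst should deliver hydride to the aryl ketone in the sense that turns acetophenone into (S)-1-phenylethanol, giving the (3S)-carbinol while the α-centre racemises through the enol, and the configuration at C2 of 9 is left open because step 6 corrects it.

Step 6
Reactants: 9 tert-butyl (3S)-3-[4-(benzyloxy)-3,5-dimethoxyphenyl]-3-hydroxy-2-[3-methoxy-5-(3-methoxy-3-oxopropyl)-2-(trifluoromethylsulfonyloxy)phenyl]propanoate (mixture of C2 epimers)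
Product: 11 tert-butyl (2S,3S)-2-[4-(benzyloxy)-3,5-dimethoxyphenyl]-7-methoxy-5-(3-methoxy-3-oxopropyl)-2,3-dihydro-1-benzofuran-3-carboxylate, via C3-epimeric cyclised esters 10 (not isolated)
Conditions: Pd(OAc)2 (cat.), 2-(di-tert-butylphosphino)-1,1'-binaphthyl (cat.), K3PO4, toluene, 80 °C; then NaOMe (cat.), MeOH, rt to 40 °C
Reagents that add atoms: none
Why: Pd(OAc)2 is reduced in situ to zerovalent palladium, which inserts into the C7a–OTf bond; phosphate-assisted binding of the C2 hydroxyl gives a six-membered aryl(alkoxo) complex of divalent palladium, and C–O reductive elimination forms the O1–C7a bond. The closest known reaction type is the Buchwald–Hartwig intramolecular etherification of aryl halides and sulfonates by secondary alcohols, which retains the carbinol configuration. Ring B closes as a five-membered ring from that palladacycle, formally a 5-exo attack of the C2 oxygen on C7a of ring A. C2 keeps the S configuration from step 5 because no bond to it is made or broken, whereas C3 is set under thermodynamic control: methoxide enolises the benzylic, α-ester C3–H of 10 and reprotonation places the ester trans to the 2-aryl group, so both epimers of 9 should converge on 11. The step needs O-arylation to outrun retro-aldol cleavage and β-hydride elimination; the weak, insoluble K3PO4 forms alkoxide essentially only at palladium, and the bulky di-tert-butylbiaryl phosphine accelerates reductive elimination. Regiochemistry is fixed because the triflate marks C7a alone.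

Step 7
Reactants: 11 tert-butyl (2S,3S)-2-[4-(benzyloxy)-3,5-dimethoxyphenyl]-7-methoxy-5-(3-methoxy-3-oxopropyl)-2,3-dihydro-1-benzofuran-3-carboxylate
Product: 12 3-[(2S,3R)-2-[4-(benzyloxy)-3,5-dimethoxyphenyl]-3-(hydroxymethyl)-7-methoxy-2,3-dihydro-1-benzofuran-5-yl]propan-1-ol
Conditions: LiAlH4, THF, 0 °C to rt; then Na2SO4·10H2O
Reagents that add atoms: none
Why: Hydride reduction of both esters (tert-butyl ester at C3, methyl ester of the side chain) to primary alcohols; C2 and C3 are not touched, and the descriptor at C3 changes from S to R only through the priority rules.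

Step 8
Reactants: 12 3-[(2S,3R)-2-[4-(benzyloxy)-3,5-dimethoxyphenyl]-3-(hydroxymethyl)-7-methoxy-2,3-dihydro-1-benzofuran-5-yl]propan-1-ol
Product: 13 4-[(2S,3R)-3-(hydroxymethyl)-5-(3-hydroxypropyl)-7-methoxy-2,3-dihydro-1-benzofuran-2-yl]-2,6-dimethoxyphenol (CNP0188630.1)
Conditions: H2 (1 atm), Pd/C (palladium on carbon), EtOAc/MeOH, rt
Reagents that add atoms: none
Why: Catalytic hydrogenolysis of the benzyl aryl ether frees the phenol; this ether should cleave much faster than the cyclic benzylic C2–O1 bond, so the reaction is stopped after one equivalent of hydrogen.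

Compound list
1 | methyl 3-(4-hydroxy-3-methoxyphenyl)propanoate | COC(=O)CCc1ccc(O)c(OC)c1 | starting material
2 | methyl 3-(4-hydroxy-3-iodo-5-methoxyphenyl)propanoate | COC(=O)CCc1cc(I)c(O)c(OC)c1 | intermediate
3 | methyl 3-[3-iodo-5-methoxy-4-(trifluoromethylsulfonyloxy)phenyl]propanoate | COC(=O)CCc1cc(I)c(OS(=O)(=O)C(F)(F)F)c(OC)c1 | intermediate
4 | (2-tert-butoxy-2-oxoethyl)zinc bromide | CC(C)(C)OC(=O)C[Zn]Br | starting material
5 | methyl 3-[3-(2-tert-butoxy-2-oxoethyl)-5-methoxy-4-(trifluoromethylsulfonyloxy)phenyl]propanoate | COC(=O)CCc1cc(CC(=O)OC(C)(C)C)c(OS(=O)(=O)C(F)(F)F)c(OC)c1 | intermediate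
6 | 4-(benzyloxy)-3,5-dimethoxybenzoic acid | COc1cc(C(=O)O)cc(OC)c1OCc1ccccc1 | starting material
7 | [4-(benzyloxy)-3,5-dimethoxyphenyl](1H-imidazol-1-yl)methanone (acyl imidazolide) | COc1cc(C(=O)n2ccnc2)cc(OC)c1OCc1ccccc1 | intermediate
8 | tert-butyl 3-[4-(benzyloxy)-3,5-dimethoxyphenyl]-2-[3-methoxy-5-(3-methoxy-3-oxopropyl)-2-(trifluoromethylsulfonyloxy)phenyl]-3-oxopropanoate (racemic) | COC(=O)CCc1cc(C(C(=O)OC(C)(C)C)C(=O)c2cc(OC)c(OCc3ccccc3)c(OC)c2)c(OS(=O)(=O)C(F)(F)F)c(OC)c1 | intermediate
9 | tert-butyl (3S)-3-[4-(benzyloxy)-3,5-dimethoxyphenyl]-3-hydroxy-2-[3-methoxy-5-(3-methoxy-3-oxopropyl)-2-(trifluoromethylsulfonyloxy)phenyl]propanoate (mixture of C2 epimers) | COc1cc([C@@H](O)C(c2cc(CCC(=O)OC)cc(OC)c2OS(=O)(=O)C(F)(F)F)C(=O)OC(C)(C)C)cc(OC)c1OCc1ccccc1 | intermediate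
10 | tert-butyl (2S)-2-[4-(benzyloxy)-3,5-dimethoxyphenyl]-7-methoxy-5-(3-methoxy-3-oxopropyl)-2,3-dihydro-1-benzofuran-3-carboxylate (kinetic mixture of C3 epimers) | COc1cc([C@H]2Oc3c(OC)cc(CCC(=O)OC)cc3C2C(=O)OC(C)(C)C)cc(OC)c1OCc1ccccc1 | intermediate
11 | tert-butyl (2S,3S)-2-[4-(benzyloxy)-3,5-dimethoxyphenyl]-7-methoxy-5-(3-methoxy-3-oxopropyl)-2,3-dihydro-1-benzofuran-3-carboxylate | COc1cc([C@H]2Oc3c(OC)cc(CCC(=O)OC)cc3[C@@H]2C(=O)OC(C)(C)C)cc(OC)c1OCc1ccccc1 | intermediate
12 | 3-[(2S,3R)-2-[4-(benzyloxy)-3,5-dimethoxyphenyl]-3-(hydroxymethyl)-7-methoxy-2,3-dihydro-1-benzofuran-5-yl]propan-1-ol | COc1cc([C@H]2Oc3c(OC)cc(CCCO)cc3[C@@H]2CO)cc(OC)c1OCc1ccccc1 | intermediate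
13 | 4-[(2S,3R)-3-(hydroxymethyl)-5-(3-hydroxypropyl)-7-methoxy-2,3-dihydro-1-benzofuran-2-yl]-2,6-dimethoxyphenol | COc1cc([C@H]2Oc3c(OC)cc(CCCO)cc3[C@@H]2CO)cc(OC)c1O | target

Total step count: 8. Longest linear sequence: 8 steps (from 1 to 13).

Steps most likely to fail

Step 6 (key step). Retro-aldol fragmentation or base-induced dehydration of the β-hydroxy ester, or β-hydride elimination of the palladium alkoxide to the ketone, may outrun C–O reductive elimination. The fallback removes the carbonyl group and the labile C3–H before ring closure and sets both centres by auxiliary control. It sets out from 5 and comes back to the route at 12.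
- CF3CO2H in CH2Cl2 cleaves the tert-butyl ester to the arylacetic acid F1.
- Pivaloyl chloride and Et3N, then (S)-4-benzyl-2-oxazolidinone and LiCl, give the N-acyl oxazolidinone F2.
- The Evans syn-aldol reaction (Bu2BOTf, i-Pr2NEt, CH2Cl2, −78 to 0 °C) with commercial 4-(benzyloxy)-3,5-dimethoxybenzaldehyde should give the (2S,3S) syn-aldol adduct F3.
- LiBH4 and MeOH in THF reduce the imide and the methyl ester to the triol F4.
- TBSCl (2.2 equiv) and imidazole silylate the two primary hydroxyls to the bis-silyl ether F5.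
- The palladium-catalysed etherification of step 6, now on a carbonyl-free secondary alcohol whose C3 centre is already correct, should give the silylated trans-dihydrobenzofuran F6.
- Bu4NF in THF then gives 12.

Step 5. Hydride transfer to the hindered, strongly enolised diaryl β-keto ester may stall or proceed with poor facial discrimination. The fallback changes the controlling element from outer-sphere aryl recognition to chelation of the β-keto ester. It sets out from 8 and comes back at 9: asymmetric hydrogenation with RuCl2[(R)-BINAP] under H2 (50 atm) in CH2Cl2/MeOH at 50 °C, with dynamic kinetic resolution, should deliver the same (3S)-carbinol. This fallback makes no compound outside the list (F0).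

Step 4. O-Acylation, or transfer of the triflyl group from the ortho oxygen to the enolate carbon, may compete with C-acylation. The fallback forms the C3–C3a bond instead of the C2–C3 bond and never generates the arylacetate enolate. It sets out from 3 (with 6) and comes back at 8: acid 6 is activated with 1,1'-carbonyldiimidazole to 7 and treated with Mg(O2CCH2CO2t-Bu)2 in THF to give the tert-butyl aroylacetate F7; copper-catalysed arylation of F7 with aryl iodide 3 (CuI, L-proline, Cs2CO3, DMSO, 40 °C) should give 8 directly, the triflate being inert to copper.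

Further compounds
F1 | step 6 | 2-[3-methoxy-5-(3-methoxy-3-oxopropyl)-2-(trifluoromethylsulfonyloxy)phenyl]acetic acid | COC(=O)CCc1cc(CC(=O)O)c(OS(=O)(=O)C(F)(F)F)c(OC)c1
F2 | step 6 | methyl 3-[3-{2-[(4S)-4-benzyl-2-oxo-1,3-oxazolidin-3-yl]-2-oxoethyl}-5-methoxy-4-(trifluoromethylsulfonyloxy)phenyl]propanoate | COC(=O)CCc1cc(CC(=O)N2[C@@H](Cc3ccccc3)COC2=O)c(OS(=O)(=O)C(F)(F)F)c(OC)c1
F3 | step 6 | (4S)-4-benzyl-3-[(2S,3S)-3-[4-(benzyloxy)-3,5-dimethoxyphenyl]-3-hydroxy-2-[3-methoxy-5-(3-methoxy-3-oxopropyl)-2-(trifluoromethylsulfonyloxy)phenyl]propanoyl]-1,3-oxazolidin-2-one | COc1cc([C@@H](O)[C@H](c2cc(CCC(=O)OC)cc(OC)c2OS(=O)(=O)C(F)(F)F)C(=O)N2[C@@H](Cc3ccccc3)COC2=O)cc(OC)c1OCc1ccccc1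
F4 | step 6 | (1S,2R)-1-[4-(benzyloxy)-3,5-dimethoxyphenyl]-2-[5-(3-hydroxypropyl)-3-methoxy-2-(trifluoromethylsulfonyloxy)phenyl]propane-1,3-diol | COc1cc([C@@H](O)[C@H](c2cc(CCCO)cc(OC)c2OS(=O)(=O)C(F)(F)F)CO)cc(OC)c1OCc1ccccc1
F5 | step 6 | (1S,2R)-1-[4-(benzyloxy)-3,5-dimethoxyphenyl]-3-(tert-butyldimethylsilyloxy)-2-{5-[3-(tert-butyldimethylsilyloxy)propyl]-3-methoxy-2-(trifluoromethylsulfonyloxy)phenyl}propan-1-ol | COc1cc([C@@H](O)[C@H](c2cc(CCCO[Si](C)(C)C(C)(C)C)cc(OC)c2OS(=O)(=O)C(F)(F)F)CO[Si](C)(C)C(C)(C)C)cc(OC)c1OCc1ccccc1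
F6 | step 6 | (2S,3R)-2-[4-(benzyloxy)-3,5-dimethoxyphenyl]-3-[(tert-butyldimethylsilyloxy)methyl]-5-[3-(tert-butyldimethylsilyloxy)propyl]-7-methoxy-2,3-dihydro-1-benzofuran | COc1cc([C@H]2Oc3c(OC)cc(CCCO[Si](C)(C)C(C)(C)C)cc3[C@@H]2CO[Si](C)(C)C(C)(C)C)cc(OC)c1OCc1ccccc1
F0 | step 5 | none | none
F7 | step 4 | tert-butyl 3-[4-(benzyloxy)-3,5-dimethoxyphenyl]-3-oxopropanoate | COc1cc(C(=O)CC(=O)OC(C)(C)C)cc(OC)c1OCc1ccccc1
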